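A small charge runs at a smaller percentage rate: midnight, with 11 mM of starting material, reads 11.5% target at 0.500 min, while summer, with 44 mM, reads 20.7%, though enzyme and second substrate rise with the charge in both. So we look for the concentration that sets the order of the rate.

| flask | starting material | second substrate | enzyme | remark | time |
|---|---|---|---|---|---|
| spring | 22 mM | 2 equiv | 0.01 mol% | run made earlier |  |
| midnight | 11 mM | 2 equiv | 0.01 mol% | run made earlier |  |
| summer | 44 mM | 2 equiv | 0.01 mol% | run made earlier |  |
| dusk | 22 mM | 3 equiv | 0.01 mol% | run made earlier |  |
| cedar | 22 mM | 2.00 equiv | 0.01 mol% | one stirred flow tank at steady state, fed with the mixture as stated, mean residence time 2.5 min |  |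
| larch | 22 mM (fed, over 2.50 min) | 2.00 equiv | 0.01 mol% | all but starting material at the start; starting material goes in evenly over 2.50 min, the run ends at 2.5 min | 2.5 min |
| birch | 22 mM | 2.00 equiv | 0.01 mol% | everything together in a closed stirred flask, run for 2.5 min | 2.5 min |
| ash | 22 mM | 2.00 equiv (fed, over 2.50 min) | 0.01 mol% | a stirred flask in which second substrate is dosed at a steady rate over 2.50 min without added volume, worked up at 2.5 min | 2.5 min |

| run | time / min | target / % |
|---|---|---|
| spring | 0.167 | 6.0 |
| spring | 0.500 | 16.1 |
| spring | 0.833 | 25.2 |
| spring | 1.33 | 36.7 |
| spring | 2.00 | 47.1 |
| spring | 2.50 | 52.0 |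
| midnight | 0.167 | 4.9 |
| midnight | 0.500 | 11.5 |
| midnight | 0.833 | 18.5 |
| midnight | 1.33 | 26.3 |
| midnight | 2.00 | 35.4 |
| midnight | 2.50 | 39.3 |
| summer | 0.167 | 7.4 |
| summer | 0.500 | 20.7 |
| summer | 0.833 | 31.8 |
| summer | 1.33 | 45.5 |
| summer | 2.00 | 57.2 |
| summer | 2.50 | 62.0 |
| dusk | 0.200 | 6.2 |
| dusk | 0.667 | 19.9 |
| dusk | 1.33 | 34.1 |
| dusk | 2.00 | 44.3 |
| dusk | 2.50 | 48.9 |

(each reading ± 0.3 percentage points)

- the stated concentrations are those of everything mixed, before any reaction; amounts are the same in each set-up
- the feed brings no volume worth counting
- the earlier runs were made in a closed, stirred flask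

- order of the set-ups by the amount of target at the outlet or at the end, in percent of the starting material put in, highest first (cedar / larch / birch / ash)
- amount of target at the outlet or at the end, in percent of the starting material put in, cedar
- amount of target at the outlet or at the end, in percent of the starting material put in, larch
- amount of target at the outlet or at the end, in percent of the starting material put in, birch
- amount of target at the outlet or at the end, in percent of the starting material put in, ash

The reciprocal of that reading, set against the reciprocal of the charge, gives a line through midnight and summer with slope 56.7 mM and intercept 3.54. Dusk's extra equivalent lowers the reading at 1.33 min from spring's 36.7% to 34.1%, which adds 0.474 to the reciprocal per equivalent. Taking the share of spring's 2 equiv off the intercept leaves 2.60, so the enzyme's top rate at this charge is 17.0 mM min⁻¹.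

Within a run we take second substrate as staying at its charge while starting material falls. What counts then is the working half-concentration, the starting material at which the enzyme reaches half its top rate with second substrate at full charge (an apparent Michaelis constant): 29.9 mM. It stands above the charge of 22 mM, but not far above it: by this reckoning the enzyme at the charge runs at 42.4% of its top rate, and the order in starting material there is 0.576, between zero and first order.

For larch, the feed is 8.80 mM min⁻¹. Guessing a mean standing concentration of 7.33 mM gives a rate constant of 0.456 min⁻¹. Feed against that constant leaves 13.1 mM standing at the end, hence 40.3% target.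

The weak link is that this law counts every reacted part as target. On spring, with a mean of 14.7 mM, it gives 61.4% against the reading of 52.0%. Scaling larch by that ratio, we commit to 34.2%.

The forecast gives ash > birch > cedar > larch, with cedar 36%, larch 26%, birch 52% and ash 54%. Its ground for the slowing is “That points to time-driven enzyme decay”. For larch our reckoning stands higher.

The flasks give ash > birch > cedar > larch: cedar 39.1%, larch 35.7%, birch 51.9%, ash 55.1%.

    starting material + enzyme ⇌ complex A (K = 49.0 M⁻¹, k = 3.90 × 10⁵ M⁻¹ s⁻¹)
    complex A → enzyme + target (k = 140 s⁻¹)
    second substrate + enzyme ⇌ complex B (K = 9.80 M⁻¹, k = 64000 M⁻¹ s⁻¹)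
    complex B → enzyme + second product (k = 72.0 s⁻¹)
    starting material → uncatalysed product (k = 0.00190 s⁻¹)
    target → over-reaction product (k = 0.00170 s⁻¹)
    second substrate → decomposition product (k = 4.40 × 10⁻⁶ s⁻¹)

The main reason for what larch falls short of is complex A falling back to starting material + enzyme: larch gives 35.7% with that step and 86.2% without it. Larch's highest starting material, 11.4 mM, stays below our working half-concentration. That puts 27.6% of the enzyme in complex A, and larch holds 28.5% at 2.50 min. For the neighbour of ash with 5.00 equiv of second substrate, the same quantity rises to 41.9 mM, and that flask ends at 50.2% target against 55.1% in ash.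

The readings are calculated for substances that don't exist, and the scatter is random.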